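Time first: 5.0 h is a long run for this isothermal flask, and what counts is what stands at its end.

    L + D ⇌ X (K1 = 1600 M⁻¹, k1 = 4.5 M⁻¹ s⁻¹)
    L + D ⇌ L.D (K2 = 1400 M⁻¹, k2 = 14 M⁻¹ s⁻¹)
    E ⇌ L.D, rate k3*(cs3 - [L.D]) while solid is left; crystals form when [L.D] > cs3 (cs3 = 0.11 mM, k3 = 2.0 s⁻¹)

L 2.0 mM; D 1.80 mM (in portions, 4); time 5.0 h; the portions of D follow each other after 1.0 min, the first at the start

- what is said of L.D includes E
- E is a solid; its amount is given per volume of the solution
- the reaction counts as stopped when no species that holds the L changes by six tenths of a point or more over the second half of the time
- run time (flask): 5.0 h

* why nothing more happens at 5.0 h, or that something still does (it is still moving / forward and back rates have come level / all of L has reacted / D has run out first)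
* part of the L gone at 5.0 h
* the L.D standing at 5.0 h, as a percentage of the L charged
* the X standing at 5.0 h, as a percentage of the L charged

Which numbers must be known well? The rate constants need not be. The slower way back, from X to L + D, has a half-life of 4.11 min, and the last portion of D goes in at 3.00 min; both are short against the run, so the steps are taken as level at the end (equilibrium). With E present, the free fractions of the L charge, l and d, then multiply to the solubility over the constant of L.D, per square of the L charge: the saturation product 0.0196. L and D as charged, with nothing reacted and all portions counted, multiply to 0.900, far above it, so E is expected. Both reactions take L and D one for one, so once all of D is in, l − d stands at the charge gap 0.100. A relative error in the saturation product moves l by 0.0660 per unit, and one in the D charge by 0.601, so the D charge has to be known better. The constant of X enters through the small correction x, the saturation product times 3.20.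

The reckoning gives l = 19.9% and x = 6.29%, so conversion is 80.1% and L.D 73.8%.

The forecast says forward and back rates have come level, with 80.1% converted, L.D 73.8% and X 6.3%, holding that the time “is ample for full equilibrium”.

The flask gives forward and back rates have come level, with 80.1% converted, L.D 73.8% and X 6.29%. Just before the last addition, at 0.0500 h, this flask held X at 12.8% and E at 36.2% of the L charged, half of the crystallising up to 5.0 h being done by 2.75 min. By 2.50 h X had fallen to 6.29% while E had grown to 68.3%.

In the neighbour flask with 0.45 mM of D, L and D as charged multiply to 0.225, still above the saturation product, so E is expected; the saturation product then gives the same x, and the gap 0.775 plus the correction 0.0253 gives l = 80.0% and L.D 13.7%. That flask computes to L 80.0%, L.D 13.8% and X 6.29%.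

All constants come from no measurement; the flask was simulated.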